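The runs come from a simulation with made-up constants; scatter was added.

If we reckon with the incoming ligand held at its charge, starting complex falls with one fixed half-time in each flask of that reckoning, and that clock is what we carry here.

| setting | amber | grey | ochre | south | north-west | east |
|---|---|---|---|---|---|---|
| starting complex | 0.50 M | 0.50 M | 0.50 M | 0.50 M | 0.50 M | 0.50 M |
| incoming ligand | 0.66 M | 1.3 M | 2.8 M | 2.40 M | 0.600 M | 1.20 M |
| remark | run made earlier | run made earlier | run made earlier |  |  |  |
| time |  |  |  | 2.0 h | 2.0 h | 2.0 h |

| run | time / min | starting complex / % | complex with two exchanged / % |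
|---|---|---|---|
| amber | 10.0 | 91 | 0 |
| amber | 30.0 | 72 | 0 |
| amber | 50.0 | 60 | 0 |
| amber | 80.0 | 52 | 4 |
| grey | 10.0 | 80 | 0 |
| grey | 30.0 | 60 | 5 |
| grey | 50.0 | 43 | 5 |
| grey | 80.0 | 32 | 8 |
| ochre | 20.0 | 44 | 3 |
| ochre | 40.0 | 24 | 13 |
| ochre | 60.0 | 19 | 17 |
| ochre | 80.0 | 10 | 23 |

(standard deviation of a reading: 2 percentage points)

- what has gone from starting complex into another species counts as reacted, even if it can come back

1. part of the starting complex that has reacted at the end, south
2. part of the starting complex that has reacted at the end, north-west
3. part of the starting complex that has reacted at the end, east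
4. what raising the concentration of incoming ligand from its lowest to its highest value here does to the part of the starting complex that has reacted (changes below 5 percentage points count as none) (it falls / no change / it rises)

In each earlier run we take the first reading with 60% or less of the starting complex left and divide ln(charged/left) by [incoming ligand] and the time. These three figures, each carrying the scatter of its reading, average 0.0144 M⁻¹ min⁻¹. So the half-time at charged ligand, ln(2)/(k[incoming ligand]), the pseudo-first-order half-time, is 80.2 min in north-west, 40.1 min in east and 20.0 min in south.

Over 2.0 h that clock gives 64.6%, 87.4% and 98.4% reacted in the same order. But each exchange takes incoming ligand from the flask, so we take these figures as estimates on the high side.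

The forecast went lower, by “Integrating the second-order law with ligand depletion”: 54%, 77% and 93%, and on the trend, it rises.

The flasks give 55.3%, 76.7% and 90.9%, and it rises by 36 percentage points. Each lies below the clock's figure , and the forecast's ranges hold them.

    starting complex + incoming ligand → leaving ligand + complex with one exchanged (k = 1.70 × 10⁻⁴ M⁻¹ s⁻¹)
    complex with two exchanged + incoming ligand → leaving ligand + complex with three exchanged (k = 6.10 × 10⁻⁵ M⁻¹ s⁻¹)
    complex with one exchanged + incoming ligand → leaving ligand + complex with two exchanged (k = 8.00 × 10⁻⁵ M⁻¹ s⁻¹)
    leaving ligand + starting complex ⇌ idle adduct, settled at all times (K = 2.60 M⁻¹)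

The same flask as east, read at 0.500 h, is 0.749 half-times old: the clock gives 40.5% reacted, and that flask gave 39.6%. North-west at 2.0 h is 1.50 half-times old and has not come to rest, with 45% of its starting complex and 63% of its incoming ligand still unbound. Left ten times as long, south reaches 99.8% reacted and east 97.4%, while north-west reaches 87.9% with its incoming ligand down to 5.43% of its charge.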